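**Retrosynthetic overview**

- The last C–C bond is the lactone Cα–CH2(aryl) bond. It is made by trans alkylation of the enolate of a (4R)-4-[(R)-aryl(silyloxy)methyl]butyrolactone with the C5 benzylic bromide of the dihydrobenzofuran half; four silyl ethers are removed at the end.
- The lactone half comes from an L-proline anti cross-aldol of methyl 4-oxobutanoate with O-silyl vanillin, followed by reduction and lactonisation.
- The route rests on the dihydrofuran ring O1–C2–C3–C3a–C7a with its exocyclic hydroxymethyl carbon on C3. It is read as a 2-aryl-2H-chromene whose C4 has been expelled from the ring: a trivalent-iodine ring contraction moves C4a from C4 to C3 and forms the C3–C3a bond.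
- The (S)-chromene comes from enantioselective aryl boronate addition to a 2-ethoxy-2H-chromene, itself made from 5-bromo-2-hydroxy-3-methoxybenzaldehyde via the coumarin.
- Ring order: pyran ring (step 1), contracted to the dihydrofuran (step 7); the butyrolactone ring is built separately (step 13); the halves are joined in step 15.

Key step: step 7

Assumption: the D-tartaric-acid-derived diol catalyst in step 6 is taken to give the (S)-chromene; if the sense of induction is the reverse, the L-tartaric catalyst is used.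

Abbreviation: TBS = tert-butyldimethylsilyl.

**Route**

Step 1
Reactants: 1 5-bromo-2-hydroxy-3-methoxybenzaldehyde; 2 ethyl (triphenylphosphoranylidene)acetate
Product: 4 6-bromo-8-methoxy-2H-chromen-2-one, via cinnamate ester 3 (not isolated)
Conditions: PhNEt2, reflux (ca. 215 °C)
Reagents that add atoms: none
Why: Wittig olefination of the salicylaldehyde, then thermal E/Z equilibration and lactonisation of the o-hydroxycinnamate, is a standard one-pot coumarin synthesis; no stereocentre is formed.

Step 2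
Reactants: 4 6-bromo-8-methoxy-2H-chromen-2-one
Product: 6 6-bromo-2-ethoxy-8-methoxy-2H-chromene (racemic), via lactol 5 (not isolated)
Conditions: i-Bu2AlH, toluene, −78 °C; aq. potassium sodium tartrate; crude lactol, EtOH, PPTS (cat.), rt
Reagents that add atoms: ethanol (CCO)
Why: Partial hydride reduction of the lactone to the lactol and acid-catalysed acetalisation give the cyclic mixed acetal, a benzopyrylium precursor whose racemic acetal carbon is erased in step 6.

Step 3
Reactants: 7 4-bromo-2-methoxyphenol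
Product: 8 (4-bromo-2-methoxyphenoxy)(tert-butyl)dimethylsilane
Conditions: TBSCl, imidazole, DMF, rt
Reagents that add atoms: tert-butyldimethylsilyl chloride (CC(C)(C)[Si](C)(C)Cl)
Why: Standard imidazole-promoted silylation of a phenol.

Step 4
Reactants: 8 (4-bromo-2-methoxyphenoxy)(tert-butyl)dimethylsilane
Product: 10 [4-(tert-butyldimethylsilyloxy)-3-methoxyphenyl]boronic acid, via aryllithium 9 (not isolated)
Conditions: n-BuLi, THF, −78 °C; B(Oi-Pr)3, −78 °C → rt; 1 M aq. HCl
Reagents that add atoms: triisopropyl borate (CC(C)OB(OC(C)C)OC(C)C); water (O)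
Why: Bromine–lithium exchange and borate trapping followed by hydrolysis is the usual route to an arylboronic acid; the lithium sits para to the silyloxy group, so no silyl migration is expected.

Step 5
Reactants: 10 [4-(tert-butyldimethylsilyloxy)-3-methoxyphenyl]boronic acid
Product: 11 diethyl [4-(tert-butyldimethylsilyloxy)-3-methoxyphenyl]boronate
Conditions: EtOH, toluene, 4 Å MS, reflux; evaporate, use crude
Reagents that add atoms: ethanol (CCO)
Why: Esterification of a boronic acid with removal of water gives the dialkyl boronate needed for ligand exchange with the diol catalyst.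

Step 6
Reactants: 6 6-bromo-2-ethoxy-8-methoxy-2H-chromene; 11 diethyl [4-(tert-butyldimethylsilyloxy)-3-methoxyphenyl]boronate
Product: 12 (S)-6-bromo-2-[4-(tert-butyldimethylsilyloxy)-3-methoxyphenyl]-8-methoxy-2H-chromene
Conditions: D-tartaric-acid-derived diol catalyst (N,N-dibenzyl monoamide, 10 mol %), Ce(OTf)4 (5 mol %), EtOAc, −20 °C
Reagents that add atoms: none
Why: The Lewis acid ionises the acetal to a benzopyrylium ion and the chiral diol exchanges onto boron, so the electron-rich aryl group is delivered to C2 on one face (catalytic enantioselective boronate addition to chromene acetals, a Petasis-type arylation), which sets C2 as S under catalyst control.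

Step 7
Reactants: 12 (S)-6-bromo-2-[4-(tert-butyldimethylsilyloxy)-3-methoxyphenyl]-8-methoxy-2H-chromene
Product: 14 (2S,3S)-5-bromo-2-[4-(tert-butyldimethylsilyloxy)-3-methoxyphenyl]-3-(dimethoxymethyl)-7-methoxy-2,3-dihydrobenzofuran, via iodane adduct 13 (not isolated)
Conditions: PhI(OH)OTs (1.1 equiv), MeOH, −20 → 0 °C; aq. NaHCO3
Reagents that add atoms: methanol (CO)
Why: Proposed new method: the electrophilic trivalent iodine of PhI(OH)OTs should add to C3 of the styrene-like C3=C4 bond on the face anti to the C2 aryl group while methanol captures the C4 benzylic cation (stabilised by O1 through ring B) trans to iodine, giving adduct 13; in its all-equatorial half-chair the C4–C4a bond lies antiperiplanar to the C3–I bond, so ring B carbon C4a shifts from C4 to C3 with loss of PhI and inversion at C3, and the oxocarbenium ion left at old C4 is trapped by methanol as the dimethyl acetal. The closest known reaction types are the trivalent-iodine and trivalent-thallium ring contractions of 1,2-dihydronaphthalenes to indanyl acetals and of flavanone-derived enol ethers to trans-2-aryl-2,3-dihydrobenzofuran-3-carboxylates. The five-membered ring (O1, C2, C3, C3a, C7a) is not closed by cyclisation but arises by contraction of the pyran through a semipinacol-type 1,2-aryl shift via a phenonium-like bridged transition state, which forms the C3–C3a bond. The new stereocentre C3 is controlled by the existing C2 centre, because anti addition of iodine followed by stereospecific inversion places the acetal carbon trans to the C2 aryl group (2S,3S). The step needs migration of C4a in preference to migration of the C2 aryl group, methanol displacement of the iodane, or hydride loss from C2 to a flavylium ion; the migrating carbon being ortho to O1, the methoxy push at C4, the equatorial C2 aryl group and the low temperature should secure this.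

Step 8
Reactants: 14 (2S,3S)-5-bromo-2-[4-(tert-butyldimethylsilyloxy)-3-methoxyphenyl]-3-(dimethoxymethyl)-7-methoxy-2,3-dihydrobenzofuran
Product: 16 [(2S,3R)-5-bromo-2-[4-(tert-butyldimethylsilyloxy)-3-methoxyphenyl]-7-methoxy-2,3-dihydrobenzofuran-3-yl]methanol, via aldehyde 15 (not isolated)
Conditions: 2 M aq. HCl, THF, 0 °C → rt; NaHCO3; then NaBH4, MeOH, −20 °C
Reagents that add atoms: water (O)
Why: Acetal hydrolysis and immediate borohydride reduction convert the acetal to the primary alcohol; the α-aryl β-aryloxy aldehyde is deliberately not treated with base, since retro-oxa-Michael ring opening would destroy both C2 and C3.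

Step 9
Reactants: 16 [(2S,3R)-5-bromo-2-[4-(tert-butyldimethylsilyloxy)-3-methoxyphenyl]-7-methoxy-2,3-dihydrobenzofuran-3-yl]methanol
Product: 17 (2S,3R)-5-bromo-2-[4-(tert-butyldimethylsilyloxy)-3-methoxyphenyl]-3-[(tert-butyldimethylsilyloxy)methyl]-7-methoxy-2,3-dihydrobenzofuran
Conditions: TBSCl, imidazole, DMF, rt
Reagents that add atoms: tert-butyldimethylsilyl chloride (CC(C)(C)[Si](C)(C)Cl)
Why: Standard silylation of a primary alcohol, which masks the only acidic proton before the lithiation.

Step 10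
Reactants: 17 (2S,3R)-5-bromo-2-[4-(tert-butyldimethylsilyloxy)-3-methoxyphenyl]-3-[(tert-butyldimethylsilyloxy)methyl]-7-methoxy-2,3-dihydrobenzofuran
Product: 20 [(2S,3R)-2-[4-(tert-butyldimethylsilyloxy)-3-methoxyphenyl]-3-[(tert-butyldimethylsilyloxy)methyl]-7-methoxy-2,3-dihydrobenzofuran-5-yl]methanol, via aryllithium 18 (not isolated), via aldehyde 19 (not isolated)
Conditions: n-BuLi, THF, −78 °C; DMF, −78 → 0 °C; then MeOH, NaBH4, 0 °C
Reagents that add atoms: N,N-dimethylformamide (CN(C)C=O)
Why: Bromine–lithium exchange is faster than any deprotonation at −78 °C, and formylation of the aryllithium with DMF (Bouveault aldehyde synthesis) followed by borohydride reduction in the same flask gives the benzylic alcohol without touching C2 or C3.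

Step 11
Reactants: 20 [(2S,3R)-2-[4-(tert-butyldimethylsilyloxy)-3-methoxyphenyl]-3-[(tert-butyldimethylsilyloxy)methyl]-7-methoxy-2,3-dihydrobenzofuran-5-yl]methanol
Product: 21 (2S,3R)-5-(bromomethyl)-2-[4-(tert-butyldimethylsilyloxy)-3-methoxyphenyl]-3-[(tert-butyldimethylsilyloxy)methyl]-7-methoxy-2,3-dihydrobenzofuran
Conditions: CBr4, PPh3, CH2Cl2, 0 °C; use at once
Reagents that add atoms: carbon tetrabromide (BrC(Br)(Br)Br)
Why: The Appel reaction converts a benzylic alcohol to the bromide under neutral conditions that silyl ethers tolerate.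

Step 12
Reactants: 22 4-hydroxy-3-methoxybenzaldehyde (vanillin)
Product: 23 4-(tert-butyldimethylsilyloxy)-3-methoxybenzaldehyde
Conditions: TBSCl, imidazole, DMF, rt
Reagents that add atoms: tert-butyldimethylsilyl chloride (CC(C)(C)[Si](C)(C)Cl)
Why: Standard silylation of a phenol.

Step 13
Reactants: 23 4-(tert-butyldimethylsilyloxy)-3-methoxybenzaldehyde; 24 methyl 4-oxobutanoate
Product: 27 (R)-4-[(R)-hydroxy[4-(tert-butyldimethylsilyloxy)-3-methoxyphenyl]methyl]dihydrofuran-2(3H)-one, via aldol aldehyde 25 (not isolated), via diol ester 26 (not isolated)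
Conditions: L-proline (20 mol %), DMF, 4 °C, slow addition of 24; then MeOH, NaBH4, −20 °C; aq. NH4Cl, PPTS (cat.) if lactonisation is incomplete
Reagents that add atoms: none
Why: The L-proline enamine of the 4-oxobutanoate adds to the non-enolisable aryl aldehyde through a hydrogen-bonded chair transition state (organocatalytic direct anti cross-aldol), which sets both centres (3S,4R in 25) under catalyst control; borohydride then reduces only the aldehyde, and the primary alkoxide closes onto the methyl ester faster than the hindered benzylic hydroxyl.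

Step 14
Reactants: 27 (R)-4-[(R)-hydroxy[4-(tert-butyldimethylsilyloxy)-3-methoxyphenyl]methyl]dihydrofuran-2(3H)-one
Product: 28 (R)-4-[(R)-(tert-butyldimethylsilyloxy)[4-(tert-butyldimethylsilyloxy)-3-methoxyphenyl]methyl]dihydrofuran-2(3H)-one
Conditions: TBSOTf, 2,6-lutidine, CH2Cl2, −78 → 0 °C
Reagents that add atoms: tert-butyldimethylsilyl triflate (CC(C)(C)[Si](C)(C)OS(=O)(=O)C(F)(F)F)
Why: Silyl triflate silylation of a hindered secondary benzylic alcohol, which also blocks translactonisation and retro-aldol cleavage.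

Step 15
Reactants: 28 (R)-4-[(R)-(tert-butyldimethylsilyloxy)[4-(tert-butyldimethylsilyloxy)-3-methoxyphenyl]methyl]dihydrofuran-2(3H)-one; 21 (2S,3R)-5-(bromomethyl)-2-[4-(tert-butyldimethylsilyloxy)-3-methoxyphenyl]-3-[(tert-butyldimethylsilyloxy)methyl]-7-methoxy-2,3-dihydrobenzofuran
Product: 30 tetrakis-TBS ether of the target, via lithium enolate 29 (not isolated)
Conditions: LiN(SiMe3)2, THF, −78 °C; then 21, DMPU, −78 → −30 °C
Reagents that add atoms: none
Why: Enolate alkylation of a β-substituted γ-butyrolactone takes place on the face opposite the bulky β-[aryl(silyloxy)methyl] group (substrate-controlled trans alkylation), which sets lactone C3 as R.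

Step 16
Reactants: 30 tetrakis-TBS ether of the target
Product: 31 target, (3R,4R)-4-[(R)-hydroxy(4-hydroxy-3-methoxyphenyl)methyl]-3-{[(2S,3R)-2-(4-hydroxy-3-methoxyphenyl)-3-(hydroxymethyl)-7-methoxy-2,3-dihydrobenzofuran-5-yl]methyl}dihydrofuran-2(3H)-one
Conditions: Bu4NF, AcOH (1:1, excess), THF, 0 °C → rt
Reagents that add atoms: none
Why: Fluoride-mediated desilylation of the two aryl and two alkyl silyl ethers, buffered with acetic acid so that the phenols stay protonated and quinone methide formation, lactone opening and epimerisation are suppressed.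

**Compound list**

1 | 5-bromo-2-hydroxy-3-methoxybenzaldehyde | O=Cc1cc(Br)cc(OC)c1O | starting material
2 | ethyl (triphenylphosphoranylidene)acetate | CCOC(=O)C=P(c1ccccc1)(c1ccccc1)c1ccccc1 | starting material
3 | ethyl (Z)-3-(5-bromo-2-hydroxy-3-methoxyphenyl)acrylate | CCOC(=O)/C=C\c1cc(Br)cc(OC)c1O | intermediate
4 | 6-bromo-8-methoxy-2H-chromen-2-one | O=C1C=Cc2cc(Br)cc(OC)c2O1 | intermediate
5 | 6-bromo-8-methoxy-2H-chromen-2-ol (racemic lactol) | OC1C=Cc2cc(Br)cc(OC)c2O1 | intermediate
6 | 6-bromo-2-ethoxy-8-methoxy-2H-chromene (racemic) | CCOC1C=Cc2cc(Br)cc(OC)c2O1 | intermediate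
7 | 4-bromo-2-methoxyphenol | COc1cc(Br)ccc1O | starting material
8 | (4-bromo-2-methoxyphenoxy)(tert-butyl)dimethylsilane | COc1cc(Br)ccc1O[Si](C)(C)C(C)(C)C | intermediate
9 | [4-(tert-butyldimethylsilyloxy)-3-methoxyphenyl]lithium | [Li]c1ccc(O[Si](C)(C)C(C)(C)C)c(OC)c1 | intermediate
10 | [4-(tert-butyldimethylsilyloxy)-3-methoxyphenyl]boronic acid | COc1cc(B(O)O)ccc1O[Si](C)(C)C(C)(C)C | intermediate
11 | diethyl [4-(tert-butyldimethylsilyloxy)-3-methoxyphenyl]boronate | CCOB(OCC)c1ccc(O[Si](C)(C)C(C)(C)C)c(OC)c1 | intermediate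
12 | (S)-6-bromo-2-[4-(tert-butyldimethylsilyloxy)-3-methoxyphenyl]-8-methoxy-2H-chromene | COc1cc([C@H]2Oc3c(OC)cc(Br)cc3C=C2)ccc1O[Si](C)(C)C(C)(C)C | intermediate
13 | iodane adduct of 12: 2,3-trans-3,4-trans-6-bromo-2-[4-(tert-butyldimethylsilyloxy)-3-methoxyphenyl]-4,8-dimethoxy-3-[phenyl(tosyloxy)iodanyl]chromane | COc1cc([C@H]2Oc3c(OC)cc(Br)cc3[C@@H](OC)[C@@H]2I(OS(=O)(=O)c4ccc(C)cc4)c4ccccc4)ccc1O[Si](C)(C)C(C)(C)C | intermediate
14 | (2S,3S)-5-bromo-2-[4-(tert-butyldimethylsilyloxy)-3-methoxyphenyl]-3-(dimethoxymethyl)-7-methoxy-2,3-dihydrobenzofuran (trans) | COc1cc([C@H]2Oc3c(OC)cc(Br)cc3[C@@H]2C(OC)OC)ccc1O[Si](C)(C)C(C)(C)C | intermediate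
15 | (2S,3S)-5-bromo-2-[4-(tert-butyldimethylsilyloxy)-3-methoxyphenyl]-7-methoxy-2,3-dihydrobenzofuran-3-carbaldehyde | COc1cc([C@H]2Oc3c(OC)cc(Br)cc3[C@@H]2C=O)ccc1O[Si](C)(C)C(C)(C)C | intermediate
16 | [(2S,3R)-5-bromo-2-[4-(tert-butyldimethylsilyloxy)-3-methoxyphenyl]-7-methoxy-2,3-dihydrobenzofuran-3-yl]methanol | COc1cc([C@H]2Oc3c(OC)cc(Br)cc3[C@@H]2CO)ccc1O[Si](C)(C)C(C)(C)C | intermediate
17 | (2S,3R)-5-bromo-2-[4-(tert-butyldimethylsilyloxy)-3-methoxyphenyl]-3-[(tert-butyldimethylsilyloxy)methyl]-7-methoxy-2,3-dihydrobenzofuran | COc1cc([C@H]2Oc3c(OC)cc(Br)cc3[C@@H]2CO[Si](C)(C)C(C)(C)C)ccc1O[Si](C)(C)C(C)(C)C | intermediate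
18 | 5-lithio derivative of 17 | COc1cc([C@H]2Oc3c(OC)cc([Li])cc3[C@@H]2CO[Si](C)(C)C(C)(C)C)ccc1O[Si](C)(C)C(C)(C)C | intermediate
19 | (2S,3R)-2-[4-(tert-butyldimethylsilyloxy)-3-methoxyphenyl]-3-[(tert-butyldimethylsilyloxy)methyl]-7-methoxy-2,3-dihydrobenzofuran-5-carbaldehyde | COc1cc([C@H]2Oc3c(OC)cc(C=O)cc3[C@@H]2CO[Si](C)(C)C(C)(C)C)ccc1O[Si](C)(C)C(C)(C)C | intermediate
20 | [(2S,3R)-2-[4-(tert-butyldimethylsilyloxy)-3-methoxyphenyl]-3-[(tert-butyldimethylsilyloxy)methyl]-7-methoxy-2,3-dihydrobenzofuran-5-yl]methanol | COc1cc([C@H]2Oc3c(OC)cc(CO)cc3[C@@H]2CO[Si](C)(C)C(C)(C)C)ccc1O[Si](C)(C)C(C)(C)C | intermediate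
21 | (2S,3R)-5-(bromomethyl)-2-[4-(tert-butyldimethylsilyloxy)-3-methoxyphenyl]-3-[(tert-butyldimethylsilyloxy)methyl]-7-methoxy-2,3-dihydrobenzofuran | COc1cc([C@H]2Oc3c(OC)cc(CBr)cc3[C@@H]2CO[Si](C)(C)C(C)(C)C)ccc1O[Si](C)(C)C(C)(C)C | intermediate
22 | 4-hydroxy-3-methoxybenzaldehyde (vanillin) | COc1cc(C=O)ccc1O | starting material
23 | 4-(tert-butyldimethylsilyloxy)-3-methoxybenzaldehyde | COc1cc(C=O)ccc1O[Si](C)(C)C(C)(C)C | intermediate
24 | methyl 4-oxobutanoate | COC(=O)CCC=O | starting material
25 | methyl (3S,4R)-3-formyl-4-hydroxy-4-[4-(tert-butyldimethylsilyloxy)-3-methoxyphenyl]butanoate | COC(=O)C[C@H](C=O)[C@@H](O)c1ccc(O[Si](C)(C)C(C)(C)C)c(OC)c1 | intermediate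
26 | methyl (3R,4R)-4-hydroxy-3-(hydroxymethyl)-4-[4-(tert-butyldimethylsilyloxy)-3-methoxyphenyl]butanoate | COC(=O)C[C@H](CO)[C@@H](O)c1ccc(O[Si](C)(C)C(C)(C)C)c(OC)c1 | intermediate
27 | (R)-4-[(R)-hydroxy[4-(tert-butyldimethylsilyloxy)-3-methoxyphenyl]methyl]dihydrofuran-2(3H)-one | O=C1C[C@H](CO1)[C@@H](O)c2ccc(O[Si](C)(C)C(C)(C)C)c(OC)c2 | intermediate
28 | (R)-4-[(R)-(tert-butyldimethylsilyloxy)[4-(tert-butyldimethylsilyloxy)-3-methoxyphenyl]methyl]dihydrofuran-2(3H)-one | O=C1C[C@H](CO1)[C@@H](O[Si](C)(C)C(C)(C)C)c2ccc(O[Si](C)(C)C(C)(C)C)c(OC)c2 | intermediate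
29 | lithium enolate of 28 | [Li]OC1=C[C@H](CO1)[C@@H](O[Si](C)(C)C(C)(C)C)c2ccc(O[Si](C)(C)C(C)(C)C)c(OC)c2 | intermediate
30 | (3R,4R)-3-{[(2S,3R)-2-[4-(tert-butyldimethylsilyloxy)-3-methoxyphenyl]-3-[(tert-butyldimethylsilyloxy)methyl]-7-methoxy-2,3-dihydrobenzofuran-5-yl]methyl}-4-[(R)-(tert-butyldimethylsilyloxy)[4-(tert-butyldimethylsilyloxy)-3-methoxyphenyl]methyl]dihydrofuran-2(3H)-one | COc1cc([C@H]2Oc3c(OC)cc(C[C@H]4C(=O)OC[C@@H]4[C@@H](O[Si](C)(C)C(C)(C)C)c4ccc(O[Si](C)(C)C(C)(C)C)c(OC)c4)cc3[C@@H]2CO[Si](C)(C)C(C)(C)C)ccc1O[Si](C)(C)C(C)(C)C | intermediate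
31 | (3R,4R)-4-[(R)-hydroxy(4-hydroxy-3-methoxyphenyl)methyl]-3-{[(2S,3R)-2-(4-hydroxy-3-methoxyphenyl)-3-(hydroxymethyl)-7-methoxy-2,3-dihydrobenzofuran-5-yl]methyl}dihydrofuran-2(3H)-one | COc1cc([C@H]2Oc3c(OC)cc(C[C@H]4C(=O)OC[C@@H]4[C@@H](O)c4ccc(O)c(OC)c4)cc3[C@@H]2CO)ccc1O | target

**Step count**

Total: 16 steps. Longest linear sequence: 11 steps (steps 3, 4, 5, 6, 7, 8, 9, 10, 11, 15, 16, from 4-bromo-2-methoxyphenol).

**Steps most likely to fail**

1. Step 7 (proposed new method). The electron-rich C2 aryl group may migrate to C3 instead of ring carbon C4a, methanol may displace the iodane to give simple 3,4-dimethoxylation, or C2 may lose hydride to give a flavylium ion. The fallback uses known chemistry, sets out from chromene 12 and returns at alcohol 16. Mukaiyama hydration of the styrene-like double bond (Co(acac)2 cat., PhSiH3, O2, THF) should place the hydroxyl at benzylic C4 to give (2S)-6-bromo-2-[4-(tert-butyldimethylsilyloxy)-3-methoxyphenyl]-8-methoxychroman-4-ol F1. Dess–Martin oxidation then gives the flavanone, (S)-6-bromo-2-[4-(tert-butyldimethylsilyloxy)-3-methoxyphenyl]-8-methoxychroman-4-one F2. The established oxidative ring contraction of flavanones (PhI(OAc)2, HC(OMe)3, cat. H2SO4) should give methyl (2S,3S)-5-bromo-2-[4-(tert-butyldimethylsilyloxy)-3-methoxyphenyl]-7-methoxy-2,3-dihydrobenzofuran-3-carboxylate F3, and LiBH4 in THF reduces this ester to 16.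

2. Step 6. Aryl transfer to the 8-methoxy-substituted benzopyrylium ion may be slow, so that the uncatalysed racemic pathway competes and facial selectivity is poor. The fallback sets out from acetal 6 and boronate 11 and returns at chromene 12. An achiral Lewis acid alone (BF3·OEt2, CH2Cl2, −40 °C) should give racemic 6-bromo-2-[4-(tert-butyldimethylsilyloxy)-3-methoxyphenyl]-8-methoxy-2H-chromene F4, which is resolved by preparative chromatography on a chiral stationary phase (amylose tris(3,5-dimethylphenylcarbamate)) to supply (S)-12.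

3. Step 15. The electron-rich benzylic bromide may ionise and decompose before it is captured, the hindered enolate may convert incompletely, and a second alkylation may follow. The fallback sets out from lactone 28 (as enolate 29) and aldehyde 19 (isolated by leaving out the borohydride in step 10) and returns at 30. Aldol addition at −78 °C should give the 3,4-trans adduct, the α-[hydroxy(aryl)methyl] lactone F5, as a mixture of carbinol epimers. Mesylation and elimination (MsCl, Et3N, then DBU) give the (E)-α-arylidene lactone F6. Copper hydride conjugate reduction (Cu(OAc)2 and 1,2-bis(diphenylphosphino)benzene cat., polymethylhydrosiloxane, t-BuOH, toluene), followed by DBU equilibration to the more stable trans lactone, delivers 30.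

**Further compounds**

F1 | step 7 | (2S)-6-bromo-2-[4-(tert-butyldimethylsilyloxy)-3-methoxyphenyl]-8-methoxychroman-4-ol (C4 epimers) | COc1cc([C@H]2Oc3c(OC)cc(Br)cc3C(O)C2)ccc1O[Si](C)(C)C(C)(C)C
F2 | step 7 | (S)-6-bromo-2-[4-(tert-butyldimethylsilyloxy)-3-methoxyphenyl]-8-methoxychroman-4-one | COc1cc([C@H]2Oc3c(OC)cc(Br)cc3C(=O)C2)ccc1O[Si](C)(C)C(C)(C)C
F3 | step 7 | methyl (2S,3S)-5-bromo-2-[4-(tert-butyldimethylsilyloxy)-3-methoxyphenyl]-7-methoxy-2,3-dihydrobenzofuran-3-carboxylate | COc1cc([C@H]2Oc3c(OC)cc(Br)cc3[C@@H]2C(=O)OC)ccc1O[Si](C)(C)C(C)(C)C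
F4 | step 6 | racemic 6-bromo-2-[4-(tert-butyldimethylsilyloxy)-3-methoxyphenyl]-8-methoxy-2H-chromene | COc1cc(C2Oc3c(OC)cc(Br)cc3C=C2)ccc1O[Si](C)(C)C(C)(C)C
F5 | step 15 | 3,4-trans aldol adduct of 29 and 19, the α-[hydroxy(aryl)methyl] lactone (carbinol epimers) | COc1cc([C@H]2Oc3c(OC)cc(C(O)[C@H]4C(=O)OC[C@@H]4[C@@H](O[Si](C)(C)C(C)(C)C)c4ccc(O[Si](C)(C)C(C)(C)C)c(OC)c4)cc3[C@@H]2CO[Si](C)(C)C(C)(C)C)ccc1O[Si](C)(C)C(C)(C)C
F6 | step 15 | (E)-α-arylidene lactone from F5 | COc1cc([C@H]2Oc3c(OC)cc(/C=C4/C(=O)OC[C@@H]4[C@@H](O[Si](C)(C)C(C)(C)C)c4ccc(O[Si](C)(C)C(C)(C)C)c(OC)c4)cc3[C@@H]2CO[Si](C)(C)C(C)(C)C)ccc1O[Si](C)(C)C(C)(C)C
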